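The data were generated by integration with made-up constants; scatter was added.

The closed, stirred, isothermal vessel had been run twice before at the same [X] and [Z], with L as the difference.

common to all: X 1.5 M
- north-east: Z 1.5 M; L 0.55 mol%; run made earlier
- south-east: Z 1.5 M; L 0.98 mol%; run made earlier
- green: Z 1.50 M; L 0.5 mol%; time 8.0 min
- teal: Z 1.50 M; L 0.75 mol%; time 8.0 min

| run | time / min | J / % | E / % | X / % |
|---|---|---|---|---|
| north-east | 1.00 | 3.3 | 92.3 | 0 |
| north-east | 2.00 | 8.7 | 89.5 | 0 |
| north-east | 3.00 | 12.5 | 86.6 | 0 |
| north-east | 4.00 | 16.4 | 82.1 | 0 |
| north-east | 5.00 | 19.5 | 79.0 | 0 |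
| north-east | 6.00 | 22.9 | 74.9 | 1.8 |
| south-east | 0.417 | 3.2 | 79.8 | 15.3 |
| south-east | 1.00 | 7.4 | 89.7 | 0 |
| south-east | 2.00 | 13.1 | 83.8 | 0.3 |
| south-east | 3.00 | 19.7 | 77.8 | 0 |
| south-east | 4.00 | 26.1 | 71.8 | 2.7 |
| south-east | 6.00 | 36.4 | 59.8 | 0 |

(readings scatter by 1 percentage point)



* which of these there is most of at the end, counted by the X in it, green (X / J / E)
* which of these there is most of at the end, counted by the X in it, teal (X / J / E)
* amount of the one of these that there is most of at the end, in percent of the X charged, green
* amount of the one of these that there is most of at the end, in percent of the X charged, teal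

Following one molecule of X, I saw a quick first stage: X already read 0% at 1.00 min in the north-east run. The molecule then sat as E and waited to become J. At the last readings, E and J together held about 97.0%, and I took this as the plateau that the reckoning starts from.

The bench rule I tried first was a straight line: with [X] and [Z] as in these runs, J grows in proportion to loading times time. Scaled from the north-east slope, it gave J 42.8% for teal. But that line needed E to stay near its start. In the south-east run, E at 6.00 min stood at 0.667 of its value at 1.00 min, so if the rate follows [E], it had lost a third by then. Teal's loading times time is 1.02 of that south-east reading, which puts teal at this border.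

So I asked instead for a molecule's chance of surviving as E. I assumed that its chance of turning is steady and proportional to [L], which makes the decay pseudo-first-order. Then E = plateau × exp(−κ[L]t), where κ, the turnover constant, is a molecule's chance of turning per minute and per unit of [L]. The log fall of E per unit [L]t read 5.06 M⁻¹ min⁻¹ in the north-east run and 5.52 M⁻¹ min⁻¹ in the south-east run, so I took κ as 5.29 M⁻¹ min⁻¹. My reckoning gave E 70.6% for green and 60.3% for teal, and in each flask that was more than the rest of the plateau, which I counted as J.

The forecast, holding that “E then turns slowly into J”, named E for both flasks, at 72% for green and 62% for teal, higher than my figures.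

The flasks gave E at 70.0% in green and E at 59.5% in teal.

    X → E (k = 0.0760 s⁻¹)
    X + Z → Q (k = 0.00160 M⁻¹ s⁻¹)
    L + E → L + J (k = 0.0930 M⁻¹ s⁻¹)

Teal also held Q at 3.02% of the X charged at 8.00 min. In the neighbouring flask, teal was repeated with [X] at 0.60 M and the same loading, so [L] was 0.00450 M. With that [L], κ gave E 80.2%, and the flask held E at 79.7%.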